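## Retrosynthetic overview

1. The two esters go on last: the C2 angelate (mixed-anhydride acylation of the equatorial OH of a 2α,3α-diol) and the C20 (R)-2-methylbutanoate. The 8(17)-methylene comes from Cope elimination of a C17 dimethylamino group, and the 7α-OH from bulky-hydride reduction of a 7-ketone.
2. C9–C11: copper-catalysed Michael-type 1,4-addition of an (R)-linalool-derived C11–C16 Grignard reagent to a Δ5,Δ8-dien-7-one, anti to C20 (9α chain). The enolate is trapped at C8 by a Mannich reaction (C17); Li/NH3 then sets 5α-H.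
3. The dienone comes from a Δ5 olefin (allylic oxidation, Saegusa–Ito). The 2α,3α-diol comes from α-face osmylation of a Δ2 olefin made from the C3 ketone.
4. Key bond C1–C10: auxiliary-controlled, copper-catalysed intermolecular Michael addition of ethyl 2-oxocyclohexanecarboxylate to ethyl vinyl ketone sets quaternary C10 (its ester becomes C20).
5. Ring order: ring B is the purchased cyclohexanone; ring A is closed onto it by aldol condensation (Robinson annulation) and then gem-dimethylated.

Assumption: labdane numbering is used for all bicyclic compounds (C1–C10 ring carbons, C18/C19 on C4, C20 on C10, C17 on C8, C11–C16 side chain; β = the face carrying C20), and (R)-(−)-linalool of high ee, L-valine diethylamide, angelic acid and (R)-2-methylbutanoic acid are bought.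

The target is (13R)-2α-angeloyloxy-3α,7α,13-trihydroxy-9βH-labda-8(17),14-dien-20-yl (R)-2-methylbutanoate: C20 is β; H5, the 2-, 3- and 7-oxygens and the C9 side chain are all α.

## Route

Step 1
Reactants: 1 ethyl 2-oxocyclohexane-1-carboxylate; 2 L-valine diethylamide
Product: 3 ethyl 2-{[(2S)-1-(diethylamino)-3-methyl-1-oxobutan-2-yl]amino}cyclohex-1-ene-1-carboxylate (enamino ester)
Conditions: conc. HCl (cat.), 4 Å molecular sieves, toluene, 60 °C
Reagents that add atoms: none
Why: Acid-catalysed enamine condensation of the β-keto ester with the primary amine gives the hydrogen-bonded enamino ester; no new stereocentre is formed.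

Step 2
Reactants: 3 enamino ester; 4 ethyl vinyl ketone (pent-1-en-3-one)
Product: 6 ethyl (1R)-2-oxo-1-(3-oxopentyl)cyclohexane-1-carboxylate, via Michael-adduct ketimine 5 (not isolated)
Conditions: Cu(OAc)2·H2O (5 mol %), acetone, rt, 16 h; then 2 M aq. HCl, rt
Reagents that add atoms: water, O
Why: Christoffers-type copper-catalysed Michael addition: in the divalent copper chelate of the enaminoester (N, ester O, amide O) the isopropyl group blocks one face, so the enone adds to the other and sets quaternary C10 as R (recalled sense for the L-valine auxiliary; ee normally above 95 %), and acid hydrolysis returns the ketone and the auxiliary.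

Step 3
Reactants: 6 diketo ester
Product: 7 ethyl (4aR)-1-methyl-2-oxo-2,3,4,4a,5,6,7,8-octahydronaphthalene-4a-carboxylate (labdane numbering: Δ4-3-one with 4-methyl and 10β-CO2Et)
Conditions: p-TsOH·H2O (10 mol %), toluene, reflux, Dean–Stark
Reagents that add atoms: none
Why: Intramolecular aldol condensation (second stage of a Robinson annulation) closes ring A between C4 and C5 to the conjugated six-membered enone; C10 cannot epimerise.

Step 4
Reactants: 7 enone ester
Product: 8 ethyl (4aR)-1,1-dimethyl-2-oxo-1,2,3,4,4a,5,6,7-octahydronaphthalene-4a-carboxylate (3-oxo-4,4-dimethyl-Δ5(6) with 10β-CO2Et)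
Conditions: KOt-Bu (1.3 equiv), t-BuOH, rt; MeI (3 equiv), rt
Reagents that add atoms: iodomethane, CI
Why: Deconjugative α-alkylation: the extended dienolate (γ-deprotonation at C6) is methylated at C4, and the β,γ-olefin cannot return into conjugation past the new quaternary carbon.

Step 5
Reactants: 8 β,γ-unsaturated keto ester
Product: 9 C3 enol triflate of 8 (3-OTf-Δ2 and Δ5(6) diene with 10β-CO2Et)
Conditions: KN(SiMe3)2 (1.2 equiv), THF, −78 °C; PhNTf2, −78 → 0 °C
Reagents that add atoms: N-phenylbis(trifluoromethanesulfonimide), O=S(=O)(N(c1ccccc1)S(=O)(=O)C(F)(F)F)C(F)(F)F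
Why: Enolisation can only occur at C2 (C4 is quaternary), and O-sulfonylation of the enolate gives the enol triflate.

Step 6
Reactants: 9 enol triflate
Product: 10 ethyl 4,4-dimethyl-Δ2,Δ5(6)-diene-10β-carboxylate (C3 now CH)
Conditions: Pd(OAc)2 (5 mol %), PPh3 (10 mol %), HCO2H, Et3N, DMF, 60 °C
Reagents that add atoms: none
Why: Palladium-catalysed formate reduction of the enol triflate (oxidative addition, decarboxylation of formate to a palladium hydride, reductive elimination) replaces OTf by H and leaves the Δ2 olefin in place.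

Step 7
Reactants: 10 diene ester
Product: 11 Δ2,Δ5(6)-dien-20-ol (10β-CH2OH)
Conditions: LiAlH4, THF, 0 °C → reflux; Fieser work-up
Reagents that add atoms: none
Why: Hydride reduction of the hindered ester to the neopentyl primary alcohol; the isolated olefins are inert.

Step 8
Reactants: 11 dienol
Product: 12 20-O-TBS ether of 11
Conditions: TBSCl, imidazole, DMAP (cat.), DMF, 40 °C
Reagents that add atoms: tert-butyldimethylsilyl chloride, CC(C)(C)[Si](C)(C)Cl
Why: Standard silylation gives a robust neopentyl silyl ether that survives the oxidations, bases and dissolving metal that follow.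

Step 9
Reactants: 12 silyl ether diene
Product: 13 20-(TBSO)-Δ5(6)-ene-2α,3α-diol
Conditions: OsO4 (5 mol %), NMO (1.5 equiv), acetone/H2O 8:1, rt, 36 h
Reagents that add atoms: osmium tetroxide (catalyst), O=[Os](=O)(=O)=O; N-methylmorpholine N-oxide, C[N+]1([O-])CCOCC1; water, O
Why: Upjohn syn-dihydroxylation: OsO4 attacks only the disubstituted Δ2 olefin (Δ5 is flanked by two quaternary carbons) and from the α-face, opposite the axial 4β-methyl and C20 groups, setting C2 and C3 as the 2α,3α-cis-diol.

Step 10
Reactants: 13 diol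
Product: 14 2α,3α-O-isopropylidene acetal (acetonide) of 13
Conditions: Me2C(OMe)2, PPTS (cat.), CH2Cl2, rt
Reagents that add atoms: 2,2-dimethoxypropane, COC(C)(C)OC
Why: Acetal exchange onto the cis-1,2-diol gives the five-membered acetonide.

Step 11
Reactants: 14 acetonide
Product: 15 Δ5-7-ketone (20-OTBS, 2α,3α-acetonide)
Conditions: CrO3 (15 equiv), 3,5-dimethylpyrazole (15 equiv), CH2Cl2, −20 °C
Reagents that add atoms: chromium trioxide, O=[Cr](=O)=O
Why: Allylic oxidation with the CrO3–3,5-dimethylpyrazole complex; C7 is the only allylic CH2 (C4 and C10 are quaternary), so the enone forms regiospecifically.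

Step 12
Reactants: 15 enone
Product: 17 cross-conjugated Δ5,Δ8-dien-7-one, via silyl dienol ether 16 (not isolated)
Conditions: LiN(i-Pr)2 (1.3 equiv), TMSCl, THF, −78 °C; then Pd(OAc)2 (1.1 equiv), MeCN, rt
Reagents that add atoms: none
Why: Saegusa–Ito oxidation: the enone can enolise only at C8, and divalent palladium dehydrogenates the 2-silyloxydiene across C8–C9.

Step 13
Reactants: 18 (R)-(−)-linalool
Product: 19 (5R)-5-methyl-5-vinyltetrahydrofuran-2-ol (lactol, anomer mixture)
Conditions: O3, CH2Cl2, −78 °C (Sudan red 7B end-point); Me2S, −78 °C → rt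
Reagents that add atoms: ozone, [O-][O+]=O
Why: Ozonolysis cleaves the electron-rich trisubstituted olefin much faster than the vinyl group, and the γ-hydroxy aldehyde closes to the lactol; C13 (R) is untouched.

Step 14
Reactants: 19 lactol
Product: 20 (R)-5-iodo-3-methylpent-1-en-3-yl formate
Conditions: PhI(OAc)2 (1.2 equiv), I2 (1.0 equiv), cyclohexane/CH2Cl2, rt, visible light
Reagents that add atoms: iodine, [I][I]
Why: Suárez alkoxy-radical fragmentation: the anomeric hypoiodite gives an alkoxy radical whose β-scission leaves the tertiary formate and a primary C11 radical that is trapped by iodine.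

Step 15
Reactants: 20 iodo formate
Product: 21 (R)-5-iodo-3-methylpent-1-en-3-ol
Conditions: K2CO3 (0.1 equiv), MeOH, 0 °C, 30 min
Reagents that add atoms: none
Why: Base-catalysed transesterification removes the formate; the conditions are too mild for oxetane closure by the hindered tertiary alkoxide.

Step 16
Reactants: 17 dienone; 21 iodo alcohol
Product: 24 (13R)-17-(dimethylamino)-13-hydroxy-2α,3α-isopropylidenedioxy-20-(tert-butyldimethylsilyloxy)-9βH-labda-5,14-dien-7-one (9α side chain; C8 epimers), via alkoxide Grignard reagent 22 (not isolated), via bis-silyl dienol ether 23 (not isolated)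
Conditions: 21, MeMgCl (1.0 equiv), THF, −20 °C; Mg turnings, rt; then CuBr·SMe2 (20 mol %), TMSCl (4 equiv), 17, THF, −78 → −30 °C; then CH2=NMe2+ I−, CH2Cl2, rt; K2CO3, MeOH work-up
Reagents that add atoms: Eschenmoser's salt (N,N-dimethylmethyleneiminium iodide), C=[N+](C)C.[I-]
Why: Copper-catalysed Michael-type 1,4-addition of the Normant-type alkoxide Grignard reagent occurs at C9 (C5 is fully substituted) and anti to the axial C20 group, as in 1α-alkylation of steroidal 1,4-dien-3-ones, setting the 9α side chain; the silyl dienol ether then undergoes a Mannich reaction with the iminium salt only at C8.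

Step 17
Reactants: 24 amino enone
Product: 25 (13R)-17-(dimethylamino)-13-hydroxy-2α,3α-isopropylidenedioxy-20-(tert-butyldimethylsilyloxy)-5αH,9βH-labd-14-en-7-one (C8 epimers)
Conditions: Li (5 equiv), NH3(l)/THF, t-BuOH (1 equiv), −78 °C, 15 min; isoprene; NH4Cl
Reagents that add atoms: none
Why: Dissolving-metal (Birch-type) enone reduction: the β-carbon C5 is protonated axially, anti to C20, giving the trans-fused 5α-H ketone; the isolated vinyl group, amine, acetonide and silyl ether are inert.

Step 18
Reactants: 25 silyl ether ketone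
Product: 26 the corresponding C20 primary alcohol
Conditions: HF·pyridine, pyridine, THF, 0 °C → rt
Reagents that add atoms: none
Why: Fluoride desilylation under buffered, weakly acidic conditions that keep the amine protonated and so suppress β-elimination of the Mannich base.

Step 19
Reactants: 26 C20 alcohol; 27 (R)-2-methylbutanoic acid
Product: 28 C20 (R)-2-methylbutanoate of 26
Conditions: 27 (1.5 equiv), DCC, DMAP (0.2 equiv), CH2Cl2, 0 °C → rt
Reagents that add atoms: none
Why: Steglich esterification of the only acylable hydroxyl (primary C20–OH; the tertiary C13–OH does not react); the α-stereocentre of the acid is not enolised under these conditions.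

Step 20
Reactants: 28 keto ester
Product: 29 the 7α-alcohol (7α,13-diol with 17-NMe2, 2α,3α-acetonide and C20 ester)
Conditions: LiBH(s-Bu)3 (L-Selectride, 3 equiv), THF, −78 °C; aq. NH4Cl
Reagents that add atoms: none
Why: Ketone reduction with a bulky trialkylborohydride: hydride arrives equatorially from the β-side, away from the axial 9α chain and 5α-H, giving the axial 7α-alcohol; the hindered ester survives at −78 °C.

Step 21
Reactants: 29 acetonide
Product: 30 (13R)-17-(dimethylamino)-2α,3α,7α,13-tetrahydroxy-5αH,9βH-labd-14-en-20-yl (R)-2-methylbutanoate (C8 epimers)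
Conditions: AcOH/H2O 4:1, 45 °C; NaHCO3 work-up
Reagents that add atoms: none
Why: Acid-catalysed acetal hydrolysis frees the 2α,3α-diol before any allylic alcohol at C7 exists; the mild acid leaves the ester and the tertiary vinyl carbinol intact.

Step 22
Reactants: 30 amino tetraol
Product: 32 (13R)-2α,3α,7α,13-tetrahydroxy-9βH-labda-8(17),14-dien-20-yl (R)-2-methylbutanoate, via amine N-oxide 31 (not isolated)
Conditions: mCPBA (1.05 equiv), CH2Cl2, −20 °C; basic alumina filtration; then THF, 65 °C
Reagents that add atoms: none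
Why: N-oxidation followed by Cope elimination: the syn-elimination can use only H8, the single β-hydrogen, so the 8(17)-methylene forms regiospecifically and the C8 epimer mixture converges.

Step 23
Reactants: 32 tetraol ester; 33 angelic acid [(Z)-2-methylbut-2-enoic acid]
Product: 35 target CNP0391865.1, via angelic mixed anhydride 34 (not isolated)
Conditions: 33 (1.3 equiv), 2,4,6-trichlorobenzoyl chloride, Et3N, toluene, rt, 2 h; then 32, toluene, 80 °C
Reagents that add atoms: none
Why: Yamaguchi-type esterification with the preformed angelic 2,4,6-trichlorobenzoic mixed anhydride, which transfers the angeloyl group without Z→E isomerisation; the equatorial C2–OH reacts, while the axial neopentyl C3–OH, the hindered axial C7–OH and the tertiary C13–OH do not.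

## Compound list

1 | ethyl 2-oxocyclohexane-1-carboxylate | CCOC(=O)C1CCCCC1=O | starting material
2 | L-valine diethylamide | CC(C)[C@H](N)C(=O)N(CC)CC | starting material
3 | enamino ester of 1 with 2 | CCOC(=O)C1=C(N[C@@H](C(C)C)C(=O)N(CC)CC)CCCC1 | intermediate
4 | ethyl vinyl ketone | CCC(=O)C=C | starting material
5 | Michael-adduct ketimine | CCOC(=O)[C@@]1(CCC(=O)CC)CCCCC1=N[C@@H](C(C)C)C(=O)N(CC)CC | intermediate (not isolated)
6 | ethyl (1R)-2-oxo-1-(3-oxopentyl)cyclohexane-1-carboxylate | CCC(=O)CC[C@]1(C(=O)OCC)CCCCC1=O | intermediate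
7 | ethyl (4aR)-1-methyl-2-oxo-2,3,4,4a,5,6,7,8-octahydronaphthalene-4a-carboxylate | O=C1CC[C@]2(C(=O)OCC)CCCCC2=C1C | intermediate
8 | ethyl (4aR)-1,1-dimethyl-2-oxo-1,2,3,4,4a,5,6,7-octahydronaphthalene-4a-carboxylate | O=C1CC[C@]2(C(=O)OCC)CCCC=C2C1(C)C | intermediate
9 | C3 enol triflate of 8 | O=S(=O)(OC1=CC[C@]2(C(=O)OCC)CCCC=C2C1(C)C)C(F)(F)F | intermediate
10 | ethyl 4,4-dimethyl-Δ2,Δ5(6)-diene-10β-carboxylate | C1=CC[C@]2(C(=O)OCC)CCCC=C2C1(C)C | intermediate
11 | Δ2,Δ5(6)-dien-20-ol | C1=CC[C@]2(CO)CCCC=C2C1(C)C | intermediate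
12 | 20-O-TBS ether of 11 | C1=CC[C@]2(CO[Si](C)(C)C(C)(C)C)CCCC=C2C1(C)C | intermediate
13 | 20-(TBSO)-Δ5(6)-ene-2α,3α-diol | C1CCC=C2C(C)(C)[C@H](O)[C@H](O)C[C@]12CO[Si](C)(C)C(C)(C)C | intermediate
14 | 2α,3α-acetonide of 13 | C1CCC=C2C(C)(C)[C@@H]3OC(C)(C)O[C@@H]3C[C@]12CO[Si](C)(C)C(C)(C)C | intermediate
15 | Δ5-7-ketone | C1CC(=O)C=C2C(C)(C)[C@@H]3OC(C)(C)O[C@@H]3C[C@]12CO[Si](C)(C)C(C)(C)C | intermediate
16 | 7-(trimethylsilyloxy)-5,7-diene (silyl dienol ether) | C1C=C(O[Si](C)(C)C)C=C2C(C)(C)[C@@H]3OC(C)(C)O[C@@H]3C[C@]12CO[Si](C)(C)C(C)(C)C | intermediate (not isolated)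
17 | Δ5,Δ8-dien-7-one | C1=CC(=O)C=C2C(C)(C)[C@@H]3OC(C)(C)O[C@@H]3C[C@]12CO[Si](C)(C)C(C)(C)C | intermediate
18 | (R)-(−)-linalool | C=C[C@](C)(O)CCC=C(C)C | starting material
19 | (5R)-5-methyl-5-vinyltetrahydrofuran-2-ol (anomeric carbon undefined) | C=C[C@@]1(C)CCC(O)O1 | intermediate
20 | (R)-5-iodo-3-methylpent-1-en-3-yl formate | C=C[C@](C)(OC=O)CCI | intermediate
21 | (R)-5-iodo-3-methylpent-1-en-3-ol | C=C[C@](C)(O)CCI | intermediate
22 | alkoxide Grignard reagent from 21 | C=C[C@](C)(O[Mg]Cl)CC[Mg]I | intermediate (not isolated)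
23 | 9α-alkylated bis-silyl dienol ether (7-OTMS, 13-OTMS) | C=C[C@](C)(O[Si](C)(C)C)CC[C@@H]1C=C(O[Si](C)(C)C)C=C2C(C)(C)[C@@H]3OC(C)(C)O[C@@H]3C[C@]12CO[Si](C)(C)C(C)(C)C | intermediate (not isolated)
24 | (13R)-17-(dimethylamino)-13-hydroxy-2α,3α-isopropylidenedioxy-20-(TBSO)-9βH-labda-5,14-dien-7-one (C8 undefined, removed in step 22) | C=C[C@](C)(O)CC[C@@H]1C(CN(C)C)C(=O)C=C2C(C)(C)[C@@H]3OC(C)(C)O[C@@H]3C[C@]12CO[Si](C)(C)C(C)(C)C | intermediate
25 | 5αH-saturated 7-ketone from 24 | C=C[C@](C)(O)CC[C@@H]1C(CN(C)C)C(=O)C[C@H]2C(C)(C)[C@@H]3OC(C)(C)O[C@@H]3C[C@]12CO[Si](C)(C)C(C)(C)C | intermediate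
26 | C20 alcohol from 25 | C=C[C@](C)(O)CC[C@@H]1C(CN(C)C)C(=O)C[C@H]2C(C)(C)[C@@H]3OC(C)(C)O[C@@H]3C[C@]12CO | intermediate
27 | (R)-2-methylbutanoic acid | CC[C@@H](C)C(=O)O | starting material
28 | C20 (R)-2-methylbutanoate of 26 | C=C[C@](C)(O)CC[C@@H]1C(CN(C)C)C(=O)C[C@H]2C(C)(C)[C@@H]3OC(C)(C)O[C@@H]3C[C@]12COC(=O)[C@H](C)CC | intermediate
29 | 7α-alcohol from 28 | C=C[C@](C)(O)CC[C@@H]1C(CN(C)C)[C@H](O)C[C@H]2C(C)(C)[C@@H]3OC(C)(C)O[C@@H]3C[C@]12COC(=O)[C@H](C)CC | intermediate
30 | 17-(dimethylamino)-2α,3α,7α,13-tetraol C20 ester | C=C[C@](C)(O)CC[C@@H]1C(CN(C)C)[C@H](O)C[C@H]2C(C)(C)[C@H](O)[C@H](O)C[C@]12COC(=O)[C@H](C)CC | intermediate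
31 | N-oxide of 30 | C=C[C@](C)(O)CC[C@@H]1C(C[N+](C)(C)[O-])[C@H](O)C[C@H]2C(C)(C)[C@H](O)[C@H](O)C[C@]12COC(=O)[C@H](C)CC | intermediate (not isolated)
32 | (13R)-2α,3α,7α,13-tetrahydroxy-9βH-labda-8(17),14-dien-20-yl (R)-2-methylbutanoate | C=C[C@](C)(O)CC[C@@H]1C(=C)[C@H](O)C[C@H]2C(C)(C)[C@H](O)[C@H](O)C[C@]12COC(=O)[C@H](C)CC | intermediate
33 | angelic acid | C/C=C(/C)C(=O)O | starting material
34 | angelic 2,4,6-trichlorobenzoic anhydride | C/C=C(/C)C(=O)OC(=O)c1c(Cl)cc(Cl)cc1Cl | intermediate (not isolated)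
35 | (13R)-2α-angeloyloxy-3α,7α,13-trihydroxy-9βH-labda-8(17),14-dien-20-yl (R)-2-methylbutanoate | C=C[C@](C)(O)CC[C@@H]1C(=C)[C@H](O)C[C@H]2C(C)(C)[C@H](O)[C@H](OC(=O)/C(C)=C\C)C[C@]12COC(=O)[C@H](C)CC | target

## Step count and risks

Total step count: 23. Longest linear sequence: 20 steps (steps 1–12 and 16–23, from ethyl 2-oxocyclohexane-1-carboxylate); steps 13–15 make the side-chain fragment.

The three steps most likely to fail:

Step 14 (Suárez fragmentation beside a vinyl group, where the hypoiodite may add to the olefin). The fallback sets out from lactol 19. Dehydration (MsCl, Et3N, CH2Cl2, 0 °C → reflux) gives the cyclic enol ether (R)-2-methyl-2-vinyl-2,3-dihydrofuran F1. Ozonolysis of only the electron-rich enol-ether double bond (O3, CH2Cl2/MeOH, −78 °C, indicator end-point), with NaBH4/MeOH work-up that also methanolyses the tertiary formate, gives (R)-3-methylpent-4-ene-1,3-diol F2. Appel iodination of the primary hydroxyl (I2, PPh3, imidazole, 0 °C) comes back to the route at iodo alcohol 21.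

Step 16 (tandem 1,4-addition and Mannich trapping, where an unprotected alkoxide Grignard reagent must add to a neopentyl β-carbon). The fallback sets out from dienone 17 and iodide 21 and separates the two bond formations. A tin-free Giese radical addition ((Me3Si)3SiH, AIBN, benzene, 80 °C) of the primary C11 radical to C9, again anti to C20, tolerates the free hydroxyl and gives (13R)-13-hydroxy-2α,3α-isopropylidenedioxy-20-(tert-butyldimethylsilyloxy)-17-nor-9βH-labda-5,14-dien-7-one F3. Because C8 is the only enolisable position of this enone, LiN(i-Pr)2 (2.2 equiv, −78 °C) followed by CH2=NMe2+ I− installs C17 and comes back to the route at 24.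

Step 23 (site-selective angeloylation of a tetraol without Z→E isomerisation). The fallback sets out from 32. Bu2SnO (toluene, reflux, water removal) gives the 2α,3α-O-dibutylstannylene acetal of 32 F4, in which the equatorial C2 oxygen is activated. It is acylated by anhydride 34 at rt without amine base, and aqueous work-up comes back to the route at target 35.

## Further compounds

F1 | step 14 | (R)-2-methyl-2-vinyl-2,3-dihydrofuran | C=C[C@@]1(C)CC=CO1
F2 | step 14 | (R)-3-methylpent-4-ene-1,3-diol | C=C[C@](C)(O)CCO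
F3 | step 16 | (13R)-13-hydroxy-2α,3α-isopropylidenedioxy-20-(tert-butyldimethylsilyloxy)-17-nor-9βH-labda-5,14-dien-7-one | C=C[C@](C)(O)CC[C@@H]1CC(=O)C=C2C(C)(C)[C@@H]3OC(C)(C)O[C@@H]3C[C@]12CO[Si](C)(C)C(C)(C)C
F4 | step 23 | 2α,3α-O-dibutylstannylene acetal of 32 | C=C[C@](C)(O)CC[C@@H]1C(=C)[C@H](O)C[C@H]2C(C)(C)[C@@H]3O[Sn](CCCC)(CCCC)O[C@@H]3C[C@]12COC(=O)[C@H](C)CC
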